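The numbers stand for no real mixture; no experiment stands behind them.

At early times I watch blue, where each enzyme faces 1300 substrate from the first moment.

| flask | substrate | enzyme | added ligand | time | remark |
|---|---|---|---|---|---|
| violet | 0.13 M (fed, over 30.0 h) | 0.10 mM | 0.14 mM | 30 h | a stirred flask in which substrate is dosed at a steady rate over 30.0 h without added volume, worked up at 30 h |
| red | 0.13 M | 0.10 mM | 0.14 mM |  | a single well-mixed tank run continuously and read at steady state, 30 h in it on average |
| blue | 0.13 M | 0.10 mM | 0.14 mM | 30 h | everything together in a closed stirred flask, run for 30 h |

* the set-up with the highest amount of target at the outlet or at the end, in percent of the substrate put in ("none" if the first two lie within 2 percentage points) (violet / red / blue / none)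
* amount of target at the outlet or at the end, in percent of the substrate put in, violet
* amount of target at the outlet or at the end, in percent of the substrate put in, red
* amount of target at the outlet or at the end, in percent of the substrate put in, blue

- in percentages every species weighs as the substrate in it: one spent catalyst counts as two
- two of one species on the left: rate k times its square, two consumed each time
- the stated concentrations are those of everything mixed, before any reaction; amounts are the same in each set-up
- the feed brings no volume worth counting
- run time (violet): 30 h

    2 starting complex → spent catalyst (k1 = 0.43 M⁻¹ s⁻¹)
    enzyme + added ligand ⇌ idle complex (K2 = 51000 M⁻¹, k2 = 0.061 M⁻¹ s⁻¹)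
    starting complex → enzyme + target (k3 = 0.016 s⁻¹)
    substrate + enzyme ⇌ starting complex (K4 = 3.2 M⁻¹, k4 = 5.2 M⁻¹ s⁻¹)

The ladder for blue takes substrate and added ligand at their charges:

| Rung in blue | Half-time |
|---|---|
| starting complex back to enzyme and substrate | 0.427 s |
| starting complex to enzyme and target | 43.3 s |
| starting complex into spent catalyst | 11.0 h |
| enzyme into idle complex, forward step | 22.5 h |
| substrate, with the whole enzyme charge free | 37.6 h |

The first rung is faster than the second, so binding stays in balance. Starting complex over enzyme is then the binding constant times substrate, 0.416, and at the start, before idle complex forms, free enzyme is 70.6% of the catalyst.

Target forms from starting complex, so substrate decays in a pseudo-first-order way, with a constant proportional to free enzyme. Going to logarithms gives my rule. The logarithm of substrate charged over substrate left equals the mean share of the catalyst standing as free enzyme, multiplied by the turnover exponent, which is the rate constant of target formation times the binding constant times the enzyme charge times the time: 0.553.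

The third and fourth rungs are shorter than the run, so I expect the share to sink. With the share held at its start value, my rule gives blue 32.3% of target; with half that value throughout, it gives 17.7%. My reckoning stops at that bracket, and I do not reckon violet or red.

The forecast names blue as best, with violet 12.4% (11.5% to 13.3%), red 18.4% (17.4% to 19.4%) and blue 21.7% (20.7% to 22.7%). Its ground is that “Conversion is therefore catalyst-limited”.

The simulation gives violet 12.4%, red 18.4% and blue 21.7%, so blue is best.

Blue ends with 78.3% of its substrate, so the logarithm 0.245 over 0.553 reads a mean free-enzyme share of 44.3%. A neighbour of blue charged with 4.0 × 10⁻⁴ M of enzyme has an exponent of 2.21 and keeps 45.4% of its substrate, which reads a lower share of 35.7%, with spent catalyst at 51.6% of its catalyst. The largest single effect on violet against blue comes from the backward run from starting complex to substrate and enzyme: without that run, violet goes from trailing blue by 9.3 percentage points to leading it by 2.1 points.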